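**Retrosynthetic overview**
1. Target ⇐ hydrogenolysis of a bis-benzyl ether ⇐ hydroxyl-directed anti reduction of an (S)-β-hydroxy ketone (C3 is set from C5).
2. β-Hydroxy ketone ⇐ dithiane unmasking ⇐ C3–C4 bond: lithiated 2-(2-arylethyl)-1,3-dithiane (syringyl half, C1–C3) + (S)-2-(2-arylethyl)oxirane (guaiacyl half, C4–C7).
3. (S)-Oxirane ⇐ hydrolytic kinetic resolution ⇐ sulfur-ylide epoxidation of a 3-arylpropanal ⇐ Heck reaction of the aryl bromide with allyl alcohol ⇐ guaiacol ⇐ catechol.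
4. Dithiane ⇐ 3-arylpropanal ⇐ the same Heck reaction ⇐ benzylated 4-bromosyringol ⇐ 2,6-dimethoxyphenol ⇐ ortho-lithiation/oxidation of 1,3-dimethoxybenzene ⇐ resorcinol.
5. Rings: both benzene rings are bought (catechol, resorcinol) and none is built. The only rings made are the auxiliary oxirane and 1,3-dithiane, both opened again after the coupling (oxirane first, then dithiane).

Assumption: the target is named (3S,5S)-1-(4-hydroxy-3,5-dimethoxyphenyl)-7-(4-hydroxy-3-methoxyphenyl)heptane-3,5-diol (anti diol; C5 is the guaiacyl-side carbinol), and MeI, BnBr, NBS, Me3S+ I− and propane-1,3-dithiol are treated as reagents.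

**Guaiacyl branch**

Step 1
Reactants: 1 catechol
Product: 2 guaiacol (2-methoxyphenol)
Conditions: MeI (0.9 equiv), K2CO3 (1.0 equiv), acetone, reflux, N2; catechol in excess, recovered by aqueous wash
Reagents that add atoms: iodomethane, CI
Why: Williamson O-methylation of the catechol monoanion; excess diol and substoichiometric MeI suppress the dimethyl ether.

Step 2
Reactants: 2 guaiacol
Product: 3 4-bromo-2-methoxyphenol
Conditions: NBS (1.0 equiv), MeCN, 0 °C → rt
Reagents that add atoms: N-bromosuccinimide, O=C1CCC(=O)N1Br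
Why: Electrophilic aromatic bromination in a polar solvent goes para to the free hydroxyl group, the strongest donor.

Step 3
Reactants: 3 4-bromo-2-methoxyphenol
Product: 4 1-(benzyloxy)-4-bromo-2-methoxybenzene
Conditions: BnBr, K2CO3, DMF, rt
Reagents that add atoms: benzyl bromide, BrCc1ccccc1
Why: Williamson ether synthesis; the benzyl ether survives the organolithium, Lewis acid and hydride steps and is removed by hydrogenolysis at the end.

Step 4
Reactants: 4 1-(benzyloxy)-4-bromo-2-methoxybenzene; 5 allyl alcohol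
Product: 6 3-[4-(benzyloxy)-3-methoxyphenyl]propanal
Conditions: Pd(OAc)2 (3 mol%), n-Bu4NCl, NaHCO3, DMF, 90 °C
Reagents that add atoms: none
Why: Heck–Jeffery arylation of the terminal alkene carbon, after which β-hydride elimination toward the carbinol carbon delivers the saturated aldehyde directly.

Step 5
Reactants: 6 3-[4-(benzyloxy)-3-methoxyphenyl]propanal
Product: 7 racemic 2-{2-[4-(benzyloxy)-3-methoxyphenyl]ethyl}oxirane
Conditions: Me3S+ I− (1.3 equiv), n-BuLi (1.25 equiv), THF, −10 °C; then 6, −10 °C → rt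
Reagents that add atoms: trimethylsulfonium iodide, C[S+](C)C.[I-]
Why: Corey–Chaykovsky epoxidation; the unstabilised sulfonium methylide adds to the carbonyl and closes the oxirane with loss of dimethyl sulfide.

Step 6
Reactants: 7 racemic 2-{2-[4-(benzyloxy)-3-methoxyphenyl]ethyl}oxirane
Product: 8 (2S)-2-{2-[4-(benzyloxy)-3-methoxyphenyl]ethyl}oxirane
Conditions: (S,S)-(salen)Co(OAc) (0.5 mol%; trivalent cobalt; salen = N,N'-bis(3,5-di-tert-butylsalicylidene)cyclohexane-1,2-diamine dianion), H2O (0.55 equiv), THF, 0 °C → rt, 16 h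
Reagents that add atoms: none
Why: Jacobsen hydrolytic kinetic resolution; the (S,S) catalyst hydrates the (R)-epoxide selectively, so the (S)-epoxide carrying the future C5 stereocenter is recovered in high ee (at most 50% yield).

**Syringyl branch**

Step 7
Reactants: 9 resorcinol
Product: 10 1,3-dimethoxybenzene
Conditions: MeI (2.5 equiv), K2CO3, acetone, reflux
Reagents that add atoms: iodomethane, CI
Why: Double Williamson O-methylation of the diphenol.

Step 8
Reactants: 10 1,3-dimethoxybenzene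
Product: 13 2,6-dimethoxyphenol, via (2,6-dimethoxyphenyl)lithium 11 (not isolated), via dimethyl (2,6-dimethoxyphenyl)boronate 12 (not isolated)
Conditions: n-BuLi, THF, 0 °C → rt; B(OMe)3, −78 °C → rt; then AcOH, 30% H2O2, 0 °C → rt
Reagents that add atoms: n-butyllithium, [Li]CCCC (lithium of 11 only); trimethyl borate, COB(OC)OC (boron ester of 12 only); hydrogen peroxide, OO (phenol oxygen of 13)
Why: Directed ortho-metalation at C2, flanked by both methoxy groups, then borylation and boronate oxidation (carbon-to-oxygen migration) give the phenol.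

Step 9
Reactants: 13 2,6-dimethoxyphenol
Product: 14 4-bromo-2,6-dimethoxyphenol
Conditions: NBS (1.0 equiv), CHCl3, −40 °C → rt
Reagents that add atoms: N-bromosuccinimide, O=C1CCC(=O)N1Br
Why: Electrophilic aromatic bromination para to the free hydroxyl group; both ortho positions are blocked by methoxy groups.

Step 10
Reactants: 14 4-bromo-2,6-dimethoxyphenol
Product: 15 2-(benzyloxy)-5-bromo-1,3-dimethoxybenzene
Conditions: BnBr, K2CO3, DMF, 60 °C
Reagents that add atoms: benzyl bromide, BrCc1ccccc1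
Why: Williamson ether synthesis on the hindered phenoxide.

Step 11
Reactants: 15 2-(benzyloxy)-5-bromo-1,3-dimethoxybenzene; 5 allyl alcohol
Product: 16 3-[4-(benzyloxy)-3,5-dimethoxyphenyl]propanal
Conditions: Pd(OAc)2 (3 mol%), n-Bu4NCl, NaHCO3, DMF, 90 °C
Reagents that add atoms: none
Why: Heck–Jeffery arylation of allyl alcohol with β-hydride elimination toward the carbinol carbon, as in step 4.

Step 12
Reactants: 16 3-[4-(benzyloxy)-3,5-dimethoxyphenyl]propanal
Product: 17 2-{2-[4-(benzyloxy)-3,5-dimethoxyphenyl]ethyl}-1,3-dithiane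
Conditions: HS(CH2)3SH (1.1 equiv), BF3·OEt2 (0.1 equiv), CH2Cl2, 0 °C, short reaction time
Reagents that add atoms: propane-1,3-dithiol, SCCCS
Why: Lewis acid-catalysed dithioacetalisation turns the aldehyde carbon into an acyl anion equivalent (Corey–Seebach umpolung).

**Coupling and end game**

Step 13
Reactants: 17 2-{2-[4-(benzyloxy)-3,5-dimethoxyphenyl]ethyl}-1,3-dithiane; 8 (2S)-2-{2-[4-(benzyloxy)-3-methoxyphenyl]ethyl}oxirane
Product: 19 (2S)-4-[4-(benzyloxy)-3-methoxyphenyl]-1-(2-{2-[4-(benzyloxy)-3,5-dimethoxyphenyl]ethyl}-1,3-dithian-2-yl)butan-2-ol, via 2-lithio-1,3-dithiane derivative 18 (not isolated)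
Conditions: 17 (1.2 equiv), t-BuLi (1.2 equiv), THF/HMPA (10:1), −78 °C, 10 min; then 8, −78 → −20 °C; H2O quench
Reagents that add atoms: tert-butyllithium, [Li]C(C)(C)C (lithium of 18 only)
Why: Corey–Seebach alkylation; the lithiated dithiane opens the terminal epoxide at its unsubstituted carbon (SN2), so the (S) centre of 8 is carried over untouched.

Step 14
Reactants: 19 the hydroxy dithiane
Product: 20 (5S)-1-[4-(benzyloxy)-3,5-dimethoxyphenyl]-7-[4-(benzyloxy)-3-methoxyphenyl]-5-hydroxyheptan-3-one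
Conditions: MeI (10 equiv), CaCO3, MeCN/H2O (9:1), 45 °C
Reagents that add atoms: water, O
Why: Dithiane unmasking; S-methylation makes sulfur a leaving group and buffered hydrolysis releases the ketone without dehydrating the β-hydroxy ketone.

Step 15
Reactants: 20 the (5S)-β-hydroxy ketone
Product: 21 (3S,5S)-1-[4-(benzyloxy)-3,5-dimethoxyphenyl]-7-[4-(benzyloxy)-3-methoxyphenyl]heptane-3,5-diol
Conditions: Me4NBH(OAc)3 (5 equiv), MeCN/AcOH (1:1), −30 °C
Reagents that add atoms: none
Why: Evans–Saksena reduction; the C5 hydroxyl binds boron and delivers hydride intramolecularly through a chair transition state, setting C3 anti to C5, that is (3S).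

Step 16
Reactants: 21 the bis-benzyl anti diol
Product: 22 (3S,5S)-1-(4-hydroxy-3,5-dimethoxyphenyl)-7-(4-hydroxy-3-methoxyphenyl)heptane-3,5-diol (target)
Conditions: H2 (1 atm), 10% Pd/C, EtOAc/MeOH, rt
Reagents that add atoms: none
Why: Catalytic hydrogenolysis cleaves both aryl benzyl ethers and leaves the non-benzylic secondary alcohols and both stereocenters untouched.

**Compound list**
1 | catechol | Oc1ccccc1O | starting material
2 | guaiacol | COc1ccccc1O | intermediate
3 | 4-bromo-2-methoxyphenol | COc1cc(Br)ccc1O | intermediate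
4 | 1-(benzyloxy)-4-bromo-2-methoxybenzene | COc1cc(Br)ccc1OCc1ccccc1 | intermediate
5 | allyl alcohol | C=CCO | starting material
6 | 3-[4-(benzyloxy)-3-methoxyphenyl]propanal | COc1cc(CCC=O)ccc1OCc1ccccc1 | intermediate
7 | racemic 2-{2-[4-(benzyloxy)-3-methoxyphenyl]ethyl}oxirane | COc1cc(CCC2CO2)ccc1OCc1ccccc1 | intermediate
8 | (2S)-2-{2-[4-(benzyloxy)-3-methoxyphenyl]ethyl}oxirane | COc1cc(CC[C@H]2CO2)ccc1OCc1ccccc1 | intermediate
9 | resorcinol | Oc1cccc(O)c1 | starting material
10 | 1,3-dimethoxybenzene | COc1cccc(OC)c1 | intermediate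
11 | (2,6-dimethoxyphenyl)lithium | [Li]c1c(OC)cccc1OC | intermediate (not isolated)
12 | dimethyl (2,6-dimethoxyphenyl)boronate | COB(OC)c1c(OC)cccc1OC | intermediate (not isolated)
13 | 2,6-dimethoxyphenol | COc1cccc(OC)c1O | intermediate
14 | 4-bromo-2,6-dimethoxyphenol | COc1cc(Br)cc(OC)c1O | intermediate
15 | 2-(benzyloxy)-5-bromo-1,3-dimethoxybenzene | COc1cc(Br)cc(OC)c1OCc1ccccc1 | intermediate
16 | 3-[4-(benzyloxy)-3,5-dimethoxyphenyl]propanal | COc1cc(CCC=O)cc(OC)c1OCc1ccccc1 | intermediate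
17 | 2-{2-[4-(benzyloxy)-3,5-dimethoxyphenyl]ethyl}-1,3-dithiane | COc1cc(CCC2SCCCS2)cc(OC)c1OCc1ccccc1 | intermediate
18 | 2-lithio-2-{2-[4-(benzyloxy)-3,5-dimethoxyphenyl]ethyl}-1,3-dithiane | COc1cc(CCC2([Li])SCCCS2)cc(OC)c1OCc1ccccc1 | intermediate (not isolated)
19 | (2S)-4-[4-(benzyloxy)-3-methoxyphenyl]-1-(2-{2-[4-(benzyloxy)-3,5-dimethoxyphenyl]ethyl}-1,3-dithian-2-yl)butan-2-ol | COc1cc(CC[C@H](O)CC2(CCc3cc(OC)c(OCc4ccccc4)c(OC)c3)SCCCS2)ccc1OCc1ccccc1 | intermediate
20 | (5S)-1-[4-(benzyloxy)-3,5-dimethoxyphenyl]-7-[4-(benzyloxy)-3-methoxyphenyl]-5-hydroxyheptan-3-one | COc1cc(CC[C@H](O)CC(=O)CCc2cc(OC)c(OCc3ccccc3)c(OC)c2)ccc1OCc1ccccc1 | intermediate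
21 | (3S,5S)-1-[4-(benzyloxy)-3,5-dimethoxyphenyl]-7-[4-(benzyloxy)-3-methoxyphenyl]heptane-3,5-diol | COc1cc(CC[C@H](O)C[C@@H](O)CCc2cc(OC)c(OCc3ccccc3)c(OC)c2)ccc1OCc1ccccc1 | intermediate
22 | (3S,5S)-1-(4-hydroxy-3,5-dimethoxyphenyl)-7-(4-hydroxy-3-methoxyphenyl)heptane-3,5-diol | COc1cc(CC[C@H](O)C[C@@H](O)CCc2cc(OC)c(O)c(OC)c2)ccc1O | target

**Totals**
Total step count: 16. Longest linear sequence: 10 steps (steps 1–6 then 13–16, or steps 7–12 then 13–16).

**Steps most likely to fail, with fallbacks**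

Step 4 (Heck–Jeffery coupling of the electron-rich bromide 4 with allyl alcohol: slow oxidative addition, branched and unsaturated by-products; step 11 is the same reaction). The fallback sets out from 4. Bromine–lithium exchange (n-BuLi, THF, −78 °C) gives [4-(benzyloxy)-3-methoxyphenyl]lithium F1. F1 opens oxetane under BF3·OEt2 activation at −78 °C to give 3-[4-(benzyloxy)-3-methoxyphenyl]propan-1-ol F2. Dess–Martin oxidation of F2 (CH2Cl2, rt) comes back to the route at 6.

Step 9 (para-bromination of the very electron-rich phenol 13: overbromination and oxidation to the quinone are the risks). The fallback sets out from 13 and avoids both the halide and the second Heck reaction. O-Allylation (allyl bromide, K2CO3, acetone, reflux) gives 2-(allyloxy)-1,3-dimethoxybenzene F3. Heating F3 (N,N-diethylaniline, 200 °C) triggers a para-Claisen rearrangement, because both ortho positions are blocked, and gives 4-allyl-2,6-dimethoxyphenol F4. Benzylation (BnBr, K2CO3, DMF) gives 5-allyl-2-(benzyloxy)-1,3-dimethoxybenzene F5. Hydroboration with 9-BBN (THF, rt) gives 9-{3-[4-(benzyloxy)-3,5-dimethoxyphenyl]propyl}-9-borabicyclo[3.3.1]nonane F6, which NaOH/H2O2 oxidises in the same flask to 3-[4-(benzyloxy)-3,5-dimethoxyphenyl]propan-1-ol F7. Dess–Martin oxidation of F7 comes back to the route at 16.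

Step 13 (dithiane anion–epoxide coupling: incomplete lithiation of the 2-alkyl dithiane or attack on the benzyl ethers would stop the convergent step). The fallback sets out from 15 and 6 and replaces the umpolung coupling by an aldol coupling with catalyst-controlled reduction. Heck–Jeffery reaction of 15 with but-3-en-2-ol (Pd(OAc)2, n-Bu4NCl, NaHCO3, DMF, 90 °C) gives 4-[4-(benzyloxy)-3,5-dimethoxyphenyl]butan-2-one F8. LiN(i-Pr)2 (THF, −78 °C) gives the kinetic lithium enolate, lithium 4-[4-(benzyloxy)-3,5-dimethoxyphenyl]but-1-en-2-olate F9. F9 adds to aldehyde 6 to give racemic 1-[4-(benzyloxy)-3,5-dimethoxyphenyl]-7-[4-(benzyloxy)-3-methoxyphenyl]-5-hydroxyheptan-3-one F10. Dess–Martin oxidation gives 1-[4-(benzyloxy)-3,5-dimethoxyphenyl]-7-[4-(benzyloxy)-3-methoxyphenyl]heptane-3,5-dione F11. Noyori hydrogenation of F11 (H2 50 atm, RuCl2[(S)-BINAP] 1 mol%, MeOH/CH2Cl2, 50 °C) reduces both carbonyls with catalyst control to the (3S,5S) anti diol and comes back to the route at 21.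

**Further compounds**
F1 | step 4 | [4-(benzyloxy)-3-methoxyphenyl]lithium | [Li]c1ccc(OCc2ccccc2)c(OC)c1
F2 | step 4 | 3-[4-(benzyloxy)-3-methoxyphenyl]propan-1-ol | COc1cc(CCCO)ccc1OCc1ccccc1
F3 | step 9 | 2-(allyloxy)-1,3-dimethoxybenzene | C=CCOc1c(OC)cccc1OC
F4 | step 9 | 4-allyl-2,6-dimethoxyphenol | C=CCc1cc(OC)c(O)c(OC)c1
F5 | step 9 | 5-allyl-2-(benzyloxy)-1,3-dimethoxybenzene | C=CCc1cc(OC)c(OCc2ccccc2)c(OC)c1
F6 | step 9 | 9-{3-[4-(benzyloxy)-3,5-dimethoxyphenyl]propyl}-9-borabicyclo[3.3.1]nonane | COc1cc(CCCB2C3CCCC2CCC3)cc(OC)c1OCc1ccccc1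
F7 | step 9 | 3-[4-(benzyloxy)-3,5-dimethoxyphenyl]propan-1-ol | COc1cc(CCCO)cc(OC)c1OCc1ccccc1
F8 | step 13 | 4-[4-(benzyloxy)-3,5-dimethoxyphenyl]butan-2-one | COc1cc(CCC(C)=O)cc(OC)c1OCc1ccccc1
F9 | step 13 | lithium 4-[4-(benzyloxy)-3,5-dimethoxyphenyl]but-1-en-2-olate | [Li]OC(=C)CCc1cc(OC)c(OCc2ccccc2)c(OC)c1
F10 | step 13 | racemic 1-[4-(benzyloxy)-3,5-dimethoxyphenyl]-7-[4-(benzyloxy)-3-methoxyphenyl]-5-hydroxyheptan-3-one | COc1cc(CCC(O)CC(=O)CCc2cc(OC)c(OCc3ccccc3)c(OC)c2)ccc1OCc1ccccc1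
F11 | step 13 | 1-[4-(benzyloxy)-3,5-dimethoxyphenyl]-7-[4-(benzyloxy)-3-methoxyphenyl]heptane-3,5-dione | COc1cc(CCC(=O)CC(=O)CCc2cc(OC)c(OCc3ccccc3)c(OC)c2)ccc1OCc1ccccc1
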